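**Plan**

- Retrosynthesis: the C4 oxygen is removed first (C4–O back to C4–I, then to C4–H of a 3-pyridinol). The pyridinol is cut at C4a–C8a and C3–C4 to a 5-ethoxy-4-methyloxazole that carries a vinyl-ended chain on its C2. The chain is cut at the amide bond N1–C8a, at C6–C7 and at C5–C1'.
- Enabling feature: the N1–C2(CH3)–C3(O) edge of ring A (the pyridone) is the N3–C4–C5 edge of a 5-alkoxy-4-methyloxazole. C8a is already joined to C4a through C8–C7–C6–C5 of ring B (the carbocycle), so a vinyl group on C5 (the future C4a=C4) is a dienophile on a four-atom tether.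
- Forward order: the open chain is joined (C5–C1', then C6–C7, then the amide) and the oxazole is closed. Ring B and ring A then form together in one thermal step, and C4 is oxygenated last.
- Stereochemistry: C5 comes from catalyst control in a copper-catalysed asymmetric SN2' alkylation, and C8 from methyl (R)-glycidate. Both are fixed before the cycloaddition, and the cis relation is the sum of the two.

Key step: step 7

Assumption: the phosphoramidite antipode that gives the (R)-configured homoallylic bromide is chosen from the established sense of induction of this copper catalyst with alkyl Grignard reagents (both antipodes are available); ethyl L-alaninate only supplies N1, C2 and C3, and its stereocentre is erased in the oxazole.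

**Route**

Step 1
Reactants: 1 (5-bromopentyl)benzene; 2 (E)-1,4-dibromobut-2-ene
Product: 4 [(6R)-6-(bromomethyl)oct-7-en-1-yl]benzene, via (5-phenylpentyl)magnesium bromide 3 (not isolated)
Conditions: Mg, Et2O, rt; then 2 (1.2 equiv), copper thiophene-2-carboxylate Cu(O2CC4H3S) (3 mol %), BINOL-derived N,N-bis(1-phenylethyl)phosphoramidite (3.3 mol %), CH2Cl2, −78 °C
Reagents that add atoms: none
Why: Copper-catalysed enantioselective SN2' allylic alkylation of the symmetric dibromide by an alkyl Grignard reagent is an established way to 3-alkyl-4-bromobut-1-enes; the chiral copper–phosphoramidite complex selects the alkene face in the γ-attack and so sets the future C5 (R in 4), and the homoallylic bromide formed is inert to a second substitution.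

Step 2
Reactants: 4 [(6R)-6-(bromomethyl)oct-7-en-1-yl]benzene; 5 methyl (2R)-oxirane-2-carboxylate
Product: 7 methyl (2R,5S)-5-ethenyl-2-hydroxy-10-phenyldecanoate, via [(2R)-2-ethenyl-7-phenylheptyl]magnesium bromide 6 (not isolated)
Conditions: Mg, THF, rt; then added slowly to 5 (1.3 equiv), CuBr·SMe2 (10 mol %), THF, −78 to −30 °C
Reagents that add atoms: none
Why: Copper-catalysed Grignard opening of a glycidic ester takes place at the unsubstituted C3 faster than carbonyl addition at low temperature, so the C2–O bond is untouched and the R configuration of 5 becomes that of the carbinol (future C8), while the stereocentre of the Grignard reagent is not involved.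

Step 3
Reactants: 7 methyl (2R,5S)-5-ethenyl-2-hydroxy-10-phenyldecanoate
Product: 8 methyl (2R,5S)-2-[(tert-butyldimethylsilyl)oxy]-5-ethenyl-10-phenyldecanoate
Conditions: TBSCl, imidazole, DMF, rt
Reagents that add atoms: tert-butyldimethylsilyl chloride, CC(C)(C)[Si](C)(C)Cl
Why: Silyl ether formation at the secondary alcohol masks the future C8 hydroxyl against the dehydrating, thermal and organometallic steps that follow.

Step 4
Reactants: 8 methyl (2R,5S)-2-[(tert-butyldimethylsilyl)oxy]-5-ethenyl-10-phenyldecanoate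
Product: 9 (2R,5S)-2-[(tert-butyldimethylsilyl)oxy]-5-ethenyl-10-phenyldecanoic acid
Conditions: LiOH·H2O, THF/MeOH/H2O, 0 °C to rt; then 1 M HCl to pH 3 at 0 °C
Reagents that add atoms: lithium hydroxide, [Li+].[OH-]
Why: Saponification of the methyl ester; the silyl ether is stable to hydroxide and the bulky α-silyloxy group disfavours enolisation, so the carbinol centre should be kept.

Step 5
Reactants: 9 (2R,5S)-2-[(tert-butyldimethylsilyl)oxy]-5-ethenyl-10-phenyldecanoic acid; 10 ethyl L-alaninate hydrochloride
Product: 11 ethyl N-[(2R,5S)-2-[(tert-butyldimethylsilyl)oxy]-5-ethenyl-10-phenyldecanoyl]-L-alaninate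
Conditions: EDC·HCl, HOBt, i-Pr2NEt, CH2Cl2, 0 °C to rt
Reagents that add atoms: none
Why: Carbodiimide/HOBt amide coupling; an α-silyloxy acid cannot form an oxazolone, so the activated acid should not epimerise.

Step 6
Reactants: 11 ethyl N-[(2R,5S)-2-[(tert-butyldimethylsilyl)oxy]-5-ethenyl-10-phenyldecanoyl]-L-alaninate
Product: 12 2-[(1R,4S)-1-[(tert-butyldimethylsilyl)oxy]-4-ethenyl-9-phenylnonyl]-5-ethoxy-4-methyl-1,3-oxazole
Conditions: PPh3, I2, Et3N, CH2Cl2, 0 °C to rt; chromatography on Et3N-deactivated silica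
Reagents that add atoms: none
Why: Cyclodehydration of an N-acyl α-amino ester (Robinson–Gabriel type, through the iodophosphonium-activated amide) gives the 5-ethoxyoxazole; the alanine carbon becomes the sp2 C4 of the oxazole, and triethylamine is too weak a base to disturb the silyloxy-bearing centre.

Step 7
Reactants: 12 2-[(1R,4S)-1-[(tert-butyldimethylsilyl)oxy]-4-ethenyl-9-phenylnonyl]-5-ethoxy-4-methyl-1,3-oxazole
Product: 14 (5S,8R)-8-[(tert-butyldimethylsilyl)oxy]-2-methyl-5-(5-phenylpentyl)-5,6,7,8-tetrahydroquinolin-3-ol, via oxygen-bridged cycloadduct 13 (not isolated)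
Conditions: o-dichlorobenzene (0.02 M, degassed), 180 °C, sealed tube; then AcOH, 60 °C
Reagents that add atoms: none
Why: On heating, the vinyl group adds across C2 and C5 of the oxazole (the azadiene C2=N3–C4=C5) in an intramolecular [4+2] cycloaddition to give the oxygen-bridged adduct 13; its C8a–O bond then opens with loss of the C4a proton and the resulting C3 hemiketal expels ethanol, so the oxazole oxygen remains as the C3 hydroxyl and the oxazole methyl becomes the C2 methyl. The closest known reaction type is the intramolecular oxazole–olefin Diels–Alder (Kondrat'eva) pyridine synthesis, in the 5-alkoxyoxazole version that ends in 3-hydroxy-2-methylpyridines and is known to accept unactivated alkenes. Ring B closes as a six-membered carbocycle by C8a–C4a bond formation through the tether C8–C7–C6–C5 (fused mode), and ring A closes through the cycloaddition itself, by the C4a–C8a and C3–C4 bonds, followed by aromatisation. No lasting stereocentre is made: the three new sp3 centres of 13 (C3, C4a, C8a) are erased on aromatisation, so endo and exo adducts converge, and the preset C5 and C8 are not enolisable under neutral thermolysis. The selectivity needed is regiochemical (C4a to C8a, C4 to C3) and chemoselective (loss of ethanol, not water); the short tether allows only the fused orientation, and the mild acid finish is the standard way of steering such adducts to the 3-hydroxypyridine. The tether supplies the entropic help that lets an unactivated terminal alkene act as dienophile, and any C5 epimer carried from step 1 becomes the trans diastereomer, separable at this stage.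

Step 8
Reactants: 14 (5S,8R)-8-[(tert-butyldimethylsilyl)oxy]-2-methyl-5-(5-phenylpentyl)-5,6,7,8-tetrahydroquinolin-3-ol
Product: 15 (5S,8R)-8-[(tert-butyldimethylsilyl)oxy]-4-iodo-2-methyl-5-(5-phenylpentyl)-5,6,7,8-tetrahydroquinolin-3-ol
Conditions: I2, Na2CO3, THF/H2O, rt
Reagents that add atoms: iodine, II
Why: Electrophilic aromatic iodination of the pyridinolate; C4 is the only unsubstituted ring position and lies ortho to the hydroxyl.

Step 9
Reactants: 15 (5S,8R)-8-[(tert-butyldimethylsilyl)oxy]-4-iodo-2-methyl-5-(5-phenylpentyl)-5,6,7,8-tetrahydroquinolin-3-ol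
Product: 16 (5S,8R)-8-[(tert-butyldimethylsilyl)oxy]-4-iodo-3-methoxy-2-methyl-5-(5-phenylpentyl)-5,6,7,8-tetrahydroquinoline
Conditions: MeI, K2CO3, DMF, rt
Reagents that add atoms: iodomethane, CI
Why: Williamson ether synthesis on the pyridinolate; the ring nitrogen is flanked by the C2 methyl and the substituted C8a and is further deactivated by the iodine, so O-methylation should prevail over N-methylation.

Step 10
Reactants: 16 (5S,8R)-8-[(tert-butyldimethylsilyl)oxy]-4-iodo-3-methoxy-2-methyl-5-(5-phenylpentyl)-5,6,7,8-tetrahydroquinoline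
Product: 19 (5S,8R)-8-[(tert-butyldimethylsilyl)oxy]-3-methoxy-2-methyl-5-(5-phenylpentyl)-5,6,7,8-tetrahydroquinolin-4(1H)-one, via pyridin-4-ylmagnesium chloride 17 (not isolated), via dimethyl pyridin-4-ylboronate 18 (not isolated)
Conditions: i-PrMgCl·LiCl, THF, −20 °C; B(OMe)3, −20 °C to rt; then 30% H2O2, aq. NaOH, 0 °C to rt
Reagents that add atoms: hydrogen peroxide, OO
Why: Iodine–magnesium exchange is insensitive to the two ortho substituents, the aryl Grignard reagent is trapped as the boronate and oxidised (hydroxydeboronation) to the 4-hydroxypyridine, which rests as the 4(1H)-pyridone; the silyl ether and both stereocentres are not involved.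

Step 11
Reactants: 19 (5S,8R)-8-[(tert-butyldimethylsilyl)oxy]-3-methoxy-2-methyl-5-(5-phenylpentyl)-5,6,7,8-tetrahydroquinolin-4(1H)-one
Product: 20 (5S,8R)-8-hydroxy-3-methoxy-2-methyl-5-(5-phenylpentyl)-5,6,7,8-tetrahydroquinolin-4(1H)-one
Conditions: HF·pyridine, THF, 0 °C to rt
Reagents that add atoms: none
Why: Fluoride-mediated desilylation frees the C8 hydroxyl under conditions too mild to ionise this position, so the cis-(5S,8R) target should result with both centres intact.

**Compound list**

1 | (5-bromopentyl)benzene | BrCCCCCc1ccccc1 | starting material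
2 | (E)-1,4-dibromobut-2-ene | BrC/C=C/CBr | starting material
3 | (5-phenylpentyl)magnesium bromide | Br[Mg]CCCCCc1ccccc1 | intermediate
4 | [(6R)-6-(bromomethyl)oct-7-en-1-yl]benzene | BrC[C@H](CCCCCc1ccccc1)C=C | intermediate
5 | methyl (2R)-oxirane-2-carboxylate (methyl (R)-glycidate) | COC(=O)[C@H]1CO1 | starting material
6 | [(2R)-2-ethenyl-7-phenylheptyl]magnesium bromide | Br[Mg]C[C@H](CCCCCc1ccccc1)C=C | intermediate
7 | methyl (2R,5S)-5-ethenyl-2-hydroxy-10-phenyldecanoate | COC(=O)[C@H](O)CC[C@H](CCCCCc1ccccc1)C=C | intermediate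
8 | methyl (2R,5S)-2-[(tert-butyldimethylsilyl)oxy]-5-ethenyl-10-phenyldecanoate | COC(=O)[C@H](O[Si](C)(C)C(C)(C)C)CC[C@H](CCCCCc1ccccc1)C=C | intermediate
9 | (2R,5S)-2-[(tert-butyldimethylsilyl)oxy]-5-ethenyl-10-phenyldecanoic acid | OC(=O)[C@H](O[Si](C)(C)C(C)(C)C)CC[C@H](CCCCCc1ccccc1)C=C | intermediate
10 | ethyl L-alaninate hydrochloride | CCOC(=O)[C@H](C)N.Cl | starting material
11 | ethyl N-[(2R,5S)-2-[(tert-butyldimethylsilyl)oxy]-5-ethenyl-10-phenyldecanoyl]-L-alaninate | CCOC(=O)[C@H](C)NC(=O)[C@H](O[Si](C)(C)C(C)(C)C)CC[C@H](CCCCCc1ccccc1)C=C | intermediate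
12 | 2-[(1R,4S)-1-[(tert-butyldimethylsilyl)oxy]-4-ethenyl-9-phenylnonyl]-5-ethoxy-4-methyl-1,3-oxazole | CCOc1oc([C@H](O[Si](C)(C)C(C)(C)C)CC[C@H](CCCCCc2ccccc2)C=C)nc1C | intermediate
13 | oxygen-bridged cycloadduct, (5S,8R)-8-[(tert-butyldimethylsilyl)oxy]-3-ethoxy-2-methyl-5-(5-phenylpentyl)-3,4,4a,5,6,7,8,8a-octahydro-3,8a-epoxyquinoline (C3, C4a, C8a as formed, mixture) | CCOC12CC3[C@@H](CCCCCc4ccccc4)CC[C@@H](O[Si](C)(C)C(C)(C)C)C3(O1)N=C2C | intermediate
14 | (5S,8R)-8-[(tert-butyldimethylsilyl)oxy]-2-methyl-5-(5-phenylpentyl)-5,6,7,8-tetrahydroquinolin-3-ol (cis) | Cc1nc2c(cc1O)[C@@H](CCCCCc1ccccc1)CC[C@H]2O[Si](C)(C)C(C)(C)C | intermediate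
15 | (5S,8R)-8-[(tert-butyldimethylsilyl)oxy]-4-iodo-2-methyl-5-(5-phenylpentyl)-5,6,7,8-tetrahydroquinolin-3-ol | Cc1nc2c(c(I)c1O)[C@@H](CCCCCc1ccccc1)CC[C@H]2O[Si](C)(C)C(C)(C)C | intermediate
16 | (5S,8R)-8-[(tert-butyldimethylsilyl)oxy]-4-iodo-3-methoxy-2-methyl-5-(5-phenylpentyl)-5,6,7,8-tetrahydroquinoline | COc1c(C)nc2c(c1I)[C@@H](CCCCCc1ccccc1)CC[C@H]2O[Si](C)(C)C(C)(C)C | intermediate
17 | [(5S,8R)-8-[(tert-butyldimethylsilyl)oxy]-3-methoxy-2-methyl-5-(5-phenylpentyl)-5,6,7,8-tetrahydroquinolin-4-yl]magnesium chloride | COc1c(C)nc2c(c1[Mg]Cl)[C@@H](CCCCCc1ccccc1)CC[C@H]2O[Si](C)(C)C(C)(C)C | intermediate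
18 | dimethyl [(5S,8R)-8-[(tert-butyldimethylsilyl)oxy]-3-methoxy-2-methyl-5-(5-phenylpentyl)-5,6,7,8-tetrahydroquinolin-4-yl]boronate | COc1c(C)nc2c(c1B(OC)OC)[C@@H](CCCCCc1ccccc1)CC[C@H]2O[Si](C)(C)C(C)(C)C | intermediate
19 | (5S,8R)-8-[(tert-butyldimethylsilyl)oxy]-3-methoxy-2-methyl-5-(5-phenylpentyl)-5,6,7,8-tetrahydroquinolin-4(1H)-one | COc1c(C)[nH]c2c(c1=O)[C@@H](CCCCCc1ccccc1)CC[C@H]2O[Si](C)(C)C(C)(C)C | intermediate
20 | (5S,8R)-8-hydroxy-3-methoxy-2-methyl-5-(5-phenylpentyl)-5,6,7,8-tetrahydroquinolin-4(1H)-one (cis) | COc1c(C)[nH]c2c(c1=O)[C@@H](CCCCCc1ccccc1)CC[C@H]2O | target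

**Step count**

Total: 11 steps. Longest linear sequence: 11 steps (1 to 20); compounds 2, 5 and 10 enter as commercial partners.

**Steps most likely to fail, with fallbacks**

Step 7. The unactivated vinyl group may engage the electron-rich alkoxyoxazole too slowly, so that the oxazole is lost to decomposition. The bridged adduct may also aromatise by loss of water and so keep the ethoxy group. The fallback sets out from 12 and switches to the acid-promoted, inverse-electron-demand mode, in which the N-protonated oxazole is the electron-poor azadiene and acid enforces ethanol loss. Compound 12 is heated with CF3CO2H (1 equiv) in o-dichlorobenzene at 150 °C, then treated with K2CO3 in MeOH. The silyl ether is expected to be lost under these conditions, so the product should be (5S,8R)-2-methyl-5-(5-phenylpentyl)-5,6,7,8-tetrahydroquinoline-3,8-diol F1. Both hydroxyls are then silylated (TBSCl, imidazole, DMF) to (5S,8R)-3,8-bis[(tert-butyldimethylsilyl)oxy]-2-methyl-5-(5-phenylpentyl)-5,6,7,8-tetrahydroquinoline F2. The aryl silyl ether alone is cleaved (K2CO3, MeOH, rt), which returns the route to 14.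

Step 2. The Grignard reagent may add to the ester carbonyl of the glycidate in competition with epoxide opening, and bromide may open the epoxide to a halohydrin. The fallback sets out from 4 (through 6) and uses an epoxide without a carbonyl group. Copper-catalysed opening (CuI, THF, −30 °C) of tert-butyldimethyl[(2R)-oxiran-2-ylmethoxy]silane should give (2R,5S)-1-[(tert-butyldimethylsilyl)oxy]-5-ethenyl-10-phenyldecan-2-ol F3. Silylation (TBSOTf, 2,6-lutidine, CH2Cl2) gives (2R,5S)-1,2-bis[(tert-butyldimethylsilyl)oxy]-5-ethenyl-10-phenyldecane F4. Selective cleavage of the primary silyl ether (HF·pyridine, pyridine/THF, 0 °C) gives (2R,5S)-2-[(tert-butyldimethylsilyl)oxy]-5-ethenyl-10-phenyldecan-1-ol F5. Oxidation of the primary alcohol to the acid (TEMPO, PhI(OAc)2, MeCN/H2O) returns the route to 9.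

Step 10. The hindered pyridylmagnesium intermediate may be protonated before it is borylated, which amounts to loss of iodine, or the boronate may form incompletely. The fallback sets out from 16 and introduces the C4 oxygen by C–O coupling instead of by metalation. Copper-catalysed etherification with benzyl alcohol (CuI, 3,4,7,8-tetramethyl-1,10-phenanthroline, Cs2CO3, toluene, 110 °C) should give (5S,8R)-4-(benzyloxy)-8-[(tert-butyldimethylsilyl)oxy]-3-methoxy-2-methyl-5-(5-phenylpentyl)-5,6,7,8-tetrahydroquinoline F6. Hydrogenolysis (H2, Pd/C, EtOH) returns the route to 19.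

**Further compounds**

F1 | step 7 | (5S,8R)-2-methyl-5-(5-phenylpentyl)-5,6,7,8-tetrahydroquinoline-3,8-diol | Cc1nc2c(cc1O)[C@@H](CCCCCc1ccccc1)CC[C@H]2O
F2 | step 7 | (5S,8R)-3,8-bis[(tert-butyldimethylsilyl)oxy]-2-methyl-5-(5-phenylpentyl)-5,6,7,8-tetrahydroquinoline | Cc1nc2c(cc1O[Si](C)(C)C(C)(C)C)[C@@H](CCCCCc1ccccc1)CC[C@H]2O[Si](C)(C)C(C)(C)C
F3 | step 2 | (2R,5S)-1-[(tert-butyldimethylsilyl)oxy]-5-ethenyl-10-phenyldecan-2-ol | CC(C)(C)[Si](C)(C)OC[C@H](O)CC[C@H](CCCCCc1ccccc1)C=C
F4 | step 2 | (2R,5S)-1,2-bis[(tert-butyldimethylsilyl)oxy]-5-ethenyl-10-phenyldecane | CC(C)(C)[Si](C)(C)OC[C@H](O[Si](C)(C)C(C)(C)C)CC[C@H](CCCCCc1ccccc1)C=C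
F5 | step 2 | (2R,5S)-2-[(tert-butyldimethylsilyl)oxy]-5-ethenyl-10-phenyldecan-1-ol | OC[C@H](O[Si](C)(C)C(C)(C)C)CC[C@H](CCCCCc1ccccc1)C=C
F6 | step 10 | (5S,8R)-4-(benzyloxy)-8-[(tert-butyldimethylsilyl)oxy]-3-methoxy-2-methyl-5-(5-phenylpentyl)-5,6,7,8-tetrahydroquinoline | COc1c(C)nc2c(c1OCc1ccccc1)[C@@H](CCCCCc1ccccc1)CC[C@H]2O[Si](C)(C)C(C)(C)C
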